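**Plan**
- The retrosynthesis first cuts C–O bonds only: the ring B hydroquinone goes back to a para-quinone and then to its 2',5'-dimethyl ether, and the 3-OMe goes back to 3-OH and then to C3–H of a pentamethoxyflavone.
- That flavone is cut at C4a–C4, C4–C3 and O1–C2 into an ortho-iodophenol (ring A), carbon monoxide (C4) and an arylacetylene (C3, C2 and ring B).
- Enabling feature: the C4 carbonyl of ring C lies between C4a of ring A and the C3=C2 unit that carries ring B, and O1 sits on C8a next to C4a. An iodine at C4a beside a free OH at C8a is therefore enough to stitch in CO and the alkyne.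
- Forward: rings A and B are bought (3,5-dimethoxyphenol, 2,4,5-trimethoxybenzaldehyde) and ring C is the only ring built (step 5). C3 is then oxygenated and methylated, and ring B is unmasked last by oxidation to the quinone and reduction.
- Stereochemistry: the target has no stereocenter, so nothing has to be controlled.

Key step: step 5

Remark: the only stereogenic compound on the route, the flavone epoxide of step 6, is racemic and cis-fused by necessity; it is drawn as one enantiomer and its stereocenters vanish when it opens.

**Route**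

Step 1
Reactants: 1 3,5-dimethoxyphenol
Product: 2 1,3-dimethoxy-5-(methoxymethoxy)benzene
Conditions: MOMCl, i-Pr2NEt, CH2Cl2, 0 °C to rt
Reagents that add atoms: chloromethyl methyl ether (MOMCl), COCCl
Why: Base-mediated O-alkylation of the phenol (MOM protection) is routine and installs the chelating acetal oxygen that should direct the metalation of step 2.

Step 2
Reactants: 2 1,3-dimethoxy-5-(methoxymethoxy)benzene
Product: 4 2-iodo-1,5-dimethoxy-3-(methoxymethoxy)benzene, via aryllithium 3 (not isolated)
Conditions: n-BuLi, TMEDA, THF, 0 °C; then I2, THF, −78 °C to rt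
Reagents that add atoms: iodine, II
Why: Directed ortho-metalation should place lithium on the carbon between OMOM and OMe (two equivalent sites, favoured by the stronger chelating group over the site between the two OMe groups), and iodinolysis of the aryllithium gives the iodide.

Step 3
Reactants: 4 2-iodo-1,5-dimethoxy-3-(methoxymethoxy)benzene
Product: 5 2-iodo-3,5-dimethoxyphenol
Conditions: HCl (conc. aq., cat.), MeOH, 40 °C
Reagents that add atoms: none
Why: Acid-catalysed transacetalisation in methanol cleaves the MOM acetal under conditions mild enough to leave the aryl methyl ethers and the aryl iodide untouched.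

Step 4
Reactants: 6 2,4,5-trimethoxybenzaldehyde
Product: 8 1-ethynyl-2,4,5-trimethoxybenzene, via diazoalkene 7 (not isolated)
Conditions: dimethyl (1-diazo-2-oxopropyl)phosphonate, K2CO3, MeOH, rt
Reagents that add atoms: dimethyl (1-diazo-2-oxopropyl)phosphonate, CC(=O)C(=[N+]=[N-])P(=O)(OC)OC
Why: Seyferth–Gilbert homologation in its Ohira–Bestmann form, in which methanolysis of the reagent frees the diazomethylphosphonate anion, Horner–Wadsworth–Emmons-type olefination gives diazoalkene 7, and loss of N2 with a 1,2-shift should deliver the terminal alkyne under conditions that an electron-rich aldehyde tolerates.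

Step 5
Reactants: 5 2-iodo-3,5-dimethoxyphenol; 8 1-ethynyl-2,4,5-trimethoxybenzene; 9 carbon monoxide
Product: 12 5,7-dimethoxy-2-(2,4,5-trimethoxyphenyl)-4H-chromen-4-one, via ynone 10 (not isolated), via enaminone 11 (not isolated)
Conditions: PdCl2(PPh3)2 (5 mol %), CO (10 bar), Et2NH, 120 °C, autoclave
Reagents that add atoms: carbon monoxide (compound 9), [C-]#[O+]
Why: PdCl2(PPh3)2 is reduced in the flask to zerovalent palladium, which inserts into the C–I bond of 5; CO insertion gives the aroyl complex of divalent palladium, the acetylide of 8 formed with Et2NH is transferred to it, and reductive elimination closes the catalytic cycle and delivers ynone 10 with the new C4a–C4 and C4–C3 bonds. Et2NH then adds in conjugate fashion to 10 to give enaminone 11, whose β-carbon (the future C2) is attacked by the ortho-phenol oxygen with loss of Et2NH, forming O1–C2. The closest known reaction type is the palladium-catalysed carbonylative Sonogashira coupling of ortho-iodophenols with terminal alkynes followed by in situ cyclisation to flavones. Ring C closes by 6-endo-trig addition–elimination on the enaminone, formally a 6-endo-dig closure on the ynone, and no stereocenter is created. Two selectivities are needed: CO insertion must precede alkynyl transfer, otherwise direct coupling leads to a 2-arylbenzofuran, and closure must be 6-endo instead of 5-exo, which would give the aurone. The first should be secured by CO pressure, the absence of a copper salt and the two ortho substituents (OH and OMe) of 5 that retard direct alkynylation of the crowded aryl complex, the second by the amine adduct 11, in which only the β-carbon is electrophilic and the free OH at the future C8a is held within reach of it.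

Step 6
Reactants: 12 5,7-dimethoxy-2-(2,4,5-trimethoxyphenyl)-4H-chromen-4-one
Product: 14 3-hydroxy-5,7-dimethoxy-2-(2,4,5-trimethoxyphenyl)-4H-chromen-4-one, via epoxide 13 (not isolated)
Conditions: DMDO (freshly prepared solution in acetone), CH2Cl2, 0 °C to rt; concentrate; then p-TsOH·H2O (cat.), CH2Cl2, rt
Reagents that add atoms: dimethyldioxirane (DMDO), CC1(C)OO1
Why: Electrophilic epoxidation of the enol-ether-like C2=C3 bond by the dioxirane, then acid-catalysed opening of the epoxide at C2 (cation stabilised by O1 and ring B) with loss of the C3 proton, is the established flavone-to-flavonol oxidation and should give the 3-hydroxyflavone.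

Step 7
Reactants: 14 3-hydroxy-5,7-dimethoxy-2-(2,4,5-trimethoxyphenyl)-4H-chromen-4-one
Product: 15 3,5,7-trimethoxy-2-(2,4,5-trimethoxyphenyl)-4H-chromen-4-one
Conditions: MeI, K2CO3, acetone, reflux
Reagents that add atoms: iodomethane, CI
Why: Williamson O-methylation of the acidic 3-OH, the only free hydroxyl group in 14, should proceed cleanly.

Step 8
Reactants: 15 3,5,7-trimethoxy-2-(2,4,5-trimethoxyphenyl)-4H-chromen-4-one
Product: 16 2-(4-methoxy-3,6-dioxocyclohexa-1,4-dien-1-yl)-3,5,7-trimethoxy-4H-chromen-4-one
Conditions: (NH4)2Ce(NO3)6 (2.5 equiv), MeCN–H2O, 0 °C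
Reagents that add atoms: water, O
Why: Oxidative demethylation by tetravalent cerium should start at ring B, the most electron-rich ring with its para-disposed 2'- and 5'-OMe groups, where attack of water and loss of two MeOH give the para-quinone; the 4'-OMe stays as a vinylogous ester, and the meta-dimethoxy ring A, deactivated by the C4 carbonyl, cannot form a quinone.

Step 9
Reactants: 16 2-(4-methoxy-3,6-dioxocyclohexa-1,4-dien-1-yl)-3,5,7-trimethoxy-4H-chromen-4-one
Product: 17 5-O-methyloxyayanin A, 2-(2,5-dihydroxy-4-methoxyphenyl)-3,5,7-trimethoxy-4H-chromen-4-one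
Conditions: Na2S2O4, EtOAc–H2O, rt, under N2
Reagents that add atoms: none
Why: Two-electron reduction of the para-quinone by dithionite in a two-phase system should give the hydroquinone without touching the chromone, and the inert atmosphere guards against re-oxidation.

**Compound list**
1 | 3,5-dimethoxyphenol | COc1cc(O)cc(OC)c1 | starting material
2 | 1,3-dimethoxy-5-(methoxymethoxy)benzene | COCOc1cc(OC)cc(OC)c1 | intermediate
3 | [2,4-dimethoxy-6-(methoxymethoxy)phenyl]lithium | [Li]c1c(OC)cc(OC)cc1OCOC | intermediate
4 | 2-iodo-1,5-dimethoxy-3-(methoxymethoxy)benzene | COCOc1cc(OC)cc(OC)c1I | intermediate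
5 | 2-iodo-3,5-dimethoxyphenol | COc1cc(O)c(I)c(OC)c1 | intermediate
6 | 2,4,5-trimethoxybenzaldehyde | COc1cc(OC)c(C=O)cc1OC | starting material
7 | 1-(2-diazoethenyl)-2,4,5-trimethoxybenzene | COc1cc(OC)c(C=C=[N+]=[N-])cc1OC | intermediate
8 | 1-ethynyl-2,4,5-trimethoxybenzene | C#Cc1cc(OC)c(OC)cc1OC | intermediate
9 | carbon monoxide | [C-]#[O+] | starting material
10 | 1-(2-hydroxy-4,6-dimethoxyphenyl)-3-(2,4,5-trimethoxyphenyl)prop-2-yn-1-one | COc1cc(O)c(C(=O)C#Cc2cc(OC)c(OC)cc2OC)c(OC)c1 | intermediate
11 | (E)-3-(diethylamino)-1-(2-hydroxy-4,6-dimethoxyphenyl)-3-(2,4,5-trimethoxyphenyl)prop-2-en-1-one | CCN(CC)/C(c1cc(OC)c(OC)cc1OC)=C/C(=O)c1c(O)cc(OC)cc1OC | intermediate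
12 | 5,7-dimethoxy-2-(2,4,5-trimethoxyphenyl)-4H-chromen-4-one | COc1cc(OC)c2c(=O)cc(-c3cc(OC)c(OC)cc3OC)oc2c1 | intermediate
13 | 2,3-epoxy-5,7-dimethoxy-2-(2,4,5-trimethoxyphenyl)chroman-4-one (flavone 2,3-epoxide, racemic, cis-fused, one enantiomer drawn) | COc1cc(OC)c2c(c1)O[C@]1(c3cc(OC)c(OC)cc3OC)O[C@@H]1C2=O | intermediate
14 | 3-hydroxy-5,7-dimethoxy-2-(2,4,5-trimethoxyphenyl)-4H-chromen-4-one | COc1cc(OC)c2c(=O)c(O)c(-c3cc(OC)c(OC)cc3OC)oc2c1 | intermediate
15 | 3,5,7-trimethoxy-2-(2,4,5-trimethoxyphenyl)-4H-chromen-4-one | COc1cc(OC)c2c(=O)c(OC)c(-c3cc(OC)c(OC)cc3OC)oc2c1 | intermediate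
16 | 2-(4-methoxy-3,6-dioxocyclohexa-1,4-dien-1-yl)-3,5,7-trimethoxy-4H-chromen-4-one | COc1cc(OC)c2c(=O)c(OC)c(C3=CC(=O)C(OC)=CC3=O)oc2c1 | intermediate
17 | 5-O-methyloxyayanin A, 2-(2,5-dihydroxy-4-methoxyphenyl)-3,5,7-trimethoxy-4H-chromen-4-one | COc1cc(OC)c2c(=O)c(OC)c(-c3cc(O)c(OC)cc3O)oc2c1 | target

**Step count**
Total: 9 steps. Longest linear sequence: 8 steps (steps 1, 2, 3, 5, 6, 7, 8 and 9, from compound 1); step 4 supplies the alkyne branch.

**Steps most likely to fail**

Step 5. Direct, non-carbonylative alkynylation of the crowded, electron-rich aryl–palladium species may outrun CO insertion, or Et2NH may capture the acyl complex as an amide, so that little ynone is formed. The fallback builds ring C by condensation and oxidation instead. It sets out from aldehyde 6, which is condensed with purchased 1-(2-hydroxy-4,6-dimethoxyphenyl)ethanone (KOH, EtOH, rt, Claisen–Schmidt) to give the chalcone (E)-1-(2-hydroxy-4,6-dimethoxyphenyl)-3-(2,4,5-trimethoxyphenyl)prop-2-en-1-one F1. Oxidative cyclisation of F1 with catalytic I2 in DMSO at 130 °C should then give flavone 12, where the route is rejoined.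

Step 6. Oxygen transfer to the electron-rich rings A and B may compete with epoxidation of the C2=C3 bond, or the epoxide may open along other paths than to the enol. The fallback sets out from flavone 12 and uses C3 metalation instead of an electrophilic oxidant. Deprotonation at C3 with LiN(i-Pr)2 in THF at −78 °C should give 3-lithio-5,7-dimethoxy-2-(2,4,5-trimethoxyphenyl)-4H-chromen-4-one F2. Trapping with B(OMe)3 gives dimethyl [5,7-dimethoxy-4-oxo-2-(2,4,5-trimethoxyphenyl)-4H-chromen-3-yl]boronate F3, and oxidation of the C–B bond with H2O2/AcOH should give flavonol 14, where the route is rejoined.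

Step 8. One-electron oxidation may be unselective, with attack or nitration on ring A, or may run on past the quinone with loss of the 4'-methyl group. The fallback sets out from 15 and replaces the chemical oxidant by anodic oxidation. Constant-current electrolysis (Pt anode, KOH 1 % in MeOH, 0 °C) should give the quinone bis(dimethyl ketal) 3,5,7-trimethoxy-2-(3,3,4,6,6-pentamethoxycyclohexa-1,4-dien-1-yl)-4H-chromen-4-one F4. Hydrolysis of F4 with dilute HCl in acetone–H2O at rt should give quinone 16, where the route is rejoined.

**Further compounds**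
F1 | step 5 | (E)-1-(2-hydroxy-4,6-dimethoxyphenyl)-3-(2,4,5-trimethoxyphenyl)prop-2-en-1-one | COc1cc(O)c(C(=O)/C=C/c2cc(OC)c(OC)cc2OC)c(OC)c1
F2 | step 6 | 3-lithio-5,7-dimethoxy-2-(2,4,5-trimethoxyphenyl)-4H-chromen-4-one | COc1cc(OC)c2c(=O)c([Li])c(-c3cc(OC)c(OC)cc3OC)oc2c1
F3 | step 6 | dimethyl [5,7-dimethoxy-4-oxo-2-(2,4,5-trimethoxyphenyl)-4H-chromen-3-yl]boronate | COB(OC)c1c(-c2cc(OC)c(OC)cc2OC)oc2cc(OC)cc(OC)c2c1=O
F4 | step 8 | 3,5,7-trimethoxy-2-(3,3,4,6,6-pentamethoxycyclohexa-1,4-dien-1-yl)-4H-chromen-4-one | COc1cc(OC)c2c(=O)c(OC)c(C3=CC(OC)(OC)C(OC)=CC3(OC)OC)oc2c1
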